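Follow the charge.

    gas phase ⇌ dissolved gas, rate k1*(csat - [dissolved gas]) (k1 = 11 h⁻¹, csat = 200 mM)
    starting material + dissolved gas ⇌ target (K2 = 12 M⁻¹, k2 = 2.3 M⁻¹ h⁻¹)
    starting material → side product A (k3 = 0.60 h⁻¹)
    starting material + target → side product B (k4 = 0.011 M⁻¹ h⁻¹)
starting material 2.1 M; gas phase 200 mM (held); time 12 h
- percent here means starting material units held: one side product B counts as two
- at the start none of the gas is dissolved
- run time (flask): 12 h
* amount of target at 12 h, in percent of the starting material charged
* the change that raises the amount of target at 12 h, in percent of the starting material charged most ("none" if none brings more than 2 percentage points) (birch / cedar / none)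
* amount of target at 12 h, in percent of the starting material charged, after cedar
- birch: doubling the saturation concentration of gas phase, all else as stated
- cedar: doubling the transfer coefficient of step 1, all else as stated

Dissolved gas is resupplied at 11 h⁻¹ while the full charge draws on it at 4.83 h⁻¹, so this reckoning holds it at saturation. Starting material then has two pseudo-first-order exits: capture at 0.460 h⁻¹ and the passing into side product A at 0.60 h⁻¹, so the captured share of the charge is 43.4%. The way back, 0.192 h⁻¹, is slower than both exits together and enters as a correction: of each returning unit of target, the captured share comes back and the remainder is lost. Target therefore falls at 0.108 h⁻¹, the leak constant, which is the way-back constant times the uncaptured share. The passing into side product B, at 0.0231 h⁻¹ with the charge at full strength, is smaller and is dropped.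

The captured share, decayed by the leak, leaves 11.8% of the charge as target at 12 h. The transfer coefficient does not appear in this reckoning, so cedar stays at 11.8%. Birch raises the share to 60.5% and lowers the leak to 0.0757 h⁻¹, so the choice is birch.

The forecast gives 11.8%, birch, and 13.2% after cedar, which is higher than this reckoning's cedar figure. Its ground: "Doubling the saturation concentration roughly doubles the dissolved gas and so raises the target strongly".

The simulation gives 11.5% and birch, which gains 11 percentage points, while cedar gains 0.62 points and reaches 12.1%.

In the flask, target falls from 20.9% at 6.00 h to 11.5% at 12.0 h, a read decay of 0.0996 h⁻¹ against the leak constant of 0.108 h⁻¹. The neighbouring flask is the same charge read at 3.0 h, and for this reading the reckoning subtracts the decay at the summed exits from the leak term. The captured share times that difference gives 29.6%. That flask reads 26.6% target, with 9.13% starting material still there.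

(All constants are invented; no experiment stands behind them.)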